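## The problem

The target 20 is a 3-arylcoumarin without a stereocentre. Ring A is the benzo ring of the pyranone and carries the lactone oxygen O1 at C8a, a methoxy group at C5 and a free hydroxyl at C7. Ring B is a 2',4'-dihydroxyphenyl group on C3 with a prenyl chain at C3', between the two hydroxyls.

- Ring A has three oxygens in a 1,3,5 relationship that must be told apart (lactone, methyl ether, free phenol). A route from a symmetrical phloroglucinol has to solve that by hand.
- Ring B needs C-prenylation at the most hindered position of a resorcinol, which direct alkylation does not deliver.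
- The prenyl group is the fragile part. Acid closes it onto either neighbouring phenol to a chroman, singlet oxygen attacks it in an ene reaction, hydrogenation is excluded, and its benzylic–allylic CH2 is prone to oxidation while ring B is electron-rich.
- The C2' oxygen is a second trap. In an open-chain precursor with a carboxyl on the future C3 it can close a five-membered benzofuranone instead of the pyranone.
- The only stereochemical element is the geometry of the future C3=C4 double bond in open precursors. It decides whether the carboxyl can reach ring A.
- The feature that makes the key step possible is that O1 sits on C8a, ortho to C4a. In a Z 2,3-diarylacrylic acid the carboxyl oxygen lies beside the single free ortho C–H of a 2-methoxy-4-oxyphenyl ring A, the other ortho carbon being blocked by the methoxy group. An oxidative C–O closure can therefore give only the 5-methoxy-7-oxy pattern, and ring A needs two oxygens beforehand, not three.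

## Retrosynthesis

**20 from 19 (three O–acyl bonds).** No skeletal bond is cut. The phenols of 20 are masked in 19 as esters: acetate on the C7 oxygen, pivalates on the C2' and C4' oxygens. Esters are preferred to acetals or silyl ethers because methoxide removes all three in one operation that leaves the prenyl group alone, whereas acetal cleavage would bring acid next to prenyl and two free ortho phenols. The forward step only has to tolerate reversible opening of the pyranone.

**19 from 18 (O1–C8a).** The aryl C–O bond of the lactone is cut, leading to the Z 2,3-diarylacrylic acid 18. The neighbouring cuts are less attractive here: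
- O1–C2 (lactonisation of a phenol) needs a ring A aldehyde that already carries all three oxygens.
- C4–C4a (electrophilic closure onto a phenol ester) meets two non-equivalent ortho positions.
- C3–C1' (cross-coupling) still needs the finished coumarin core.

With O1–C8a formed last, ring A shrinks to a 2,4-dioxygenated benzaldehyde and closure can occur at one carbon only. The forward reaction must be a two-electron oxidation that is selective for the carboxyl/ring A pair. The ester groups are chosen to secure this:
- The pivalates deactivate ring B and its benzylic–allylic CH2 toward the anode.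
- An acetate on the oxygen para to the side chain is not an electrofugal group, unlike a silyl ether, so dearomatising ipso attack cannot end in a dienone.

**18 from 17 (no bond cut, geometry only).** The E acid 17 has the carboxyl trans to ring A and cannot close. The forward step is a sensitised E to Z isomerisation under exclusion of oxygen, with recycling of recovered 17.

**17 from 12 and 13 (the future C3=C4 bond).** A Perkin condensation joins the ring B arylacetic acid 12 to commercial 4-hydroxy-2-methoxybenzaldehyde 13. It is convergent, gives the acid directly (an ester would have to be hydrolysed beside three aryl esters), and acetylates the phenol of 13 in the flask to 14. The reacting species are the mixed anhydride 15 and, before work-up, the product mixed anhydride 16. The demand on the forward step is that the C2' ester does not transfer its acyl group and let the C2' oxygen lactonise onto the activated carboxyl. This is the reason for pivalate instead of acetate on ring B.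

**12 from 10, 9 and 8 (oxidation level and protecting-group exchange).** The carboxyl of 12 is carried as a primary alcohol through the acid step, so a free C2' phenol never faces a carboxyl. The MOM ethers of 8, needed for metalation, are removed to triol 9. The two phenols are pivaloylated selectively to 10. The alcohol is then oxidised through aldehyde 11 to 12.

**8 from 5 and 6; 5 from 2 and 3; 2 from 1 (two aryl C–C bonds).** Both ring B carbon substituents are introduced by directed ortho-metalation of resorcinol bis-MOM ether 2, made from 1.
- Lithiation between the two acetal oxygens (aryllithium 4) and reaction with prenyl bromide 3 places the prenyl group at the position that direct alkylation does not reach, giving 5.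
- A second lithiation next to one acetal oxygen (aryllithium 7) and opening of ethylene oxide 6 gives 8.
- The forward reactions must metalate the ring and not the benzylic–allylic CH2 of 5.

## Roads not taken

**Alternative 1:** The pyranone is cut at four bonds at once: O1–C8a and C4–C4a on the ring A side, C3–C4 and O1–C2 on the ring B side.
- Forward step: fluoride releases an aryne from the ortho-silylaryl triflate A2. The aryne inserts into the C=O bond of N,N-dimethylformamide A4. The ketene silyl acetal A3 of the ring B arylacetate adds to the ring-opened adduct and lactonises with loss of dimethylamine, giving the tris(methoxymethyl) ether A1.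
- Merits: it is the most convergent of the four roads. The coupling of arynes, formamides and enolate equivalents to coumarins is an established reaction type. The polarity fits, since an oxygen nucleophile adds to a 3-alkoxyaryne at the carbon remote from the alkoxy group, here C8a.
- Weak points: A2 is a tetrasubstituted benzene whose three oxygens (methyl ether, MOM ether, triflate) must be differentiated and silylated regioselectively, so the ring A problem moves into a multi-step precursor. A3 needs the same ring B arylacetic acid chemistry as the chosen route. The final removal of three MOM groups brings acid next to the prenyl group and two ortho phenols.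
- Comparison: this road is better on convergence and on the security of its key reaction type. The chosen plan sets against it a purchasable ring A partner 13, no differentiation of ring A oxygens by hand, and an end game in base only. With the preparation of A2 counted, the step counts should be similar.

**Alternative 2:** Ring B is cut at C5'–C6', C2'–C3', C4'–C5' and C1'–C2' and is built last around the prenyl group.
- Forward step: Wolff rearrangement of the coumarinyl diazo enone A6 gives a vinylketene. It takes up the prenyl siloxyalkyne A7 by [2+2] cycloaddition, four-electron ring opening and six-electron electrocyclisation (Danheiser benzannulation), giving A5 with the C2' phenol free and the C4' oxygen silylated.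
- Merits: the 1,2,3-substitution of ring B with prenyl between two oxygens arises by construction. The two ring B oxygens emerge differentiated. No metalation beside a prenyl group is needed.
- Weak points: the effort goes into the easier ring. The harder ring A, with three differentiated oxygens, must first be completed by a classical coumarin synthesis and then extended at C3 by an enone and a diazo group. A7 needs ynolate chemistry. The coumarin is itself photoactive under the conditions that generate the ketene. The sequence is long and linear.
- Comparison: this road is better in regiochemical certainty for ring B and in protecting-group economy on that ring. The chosen plan is shorter and convergent, leaves ring A simple, and makes ring B by two metalations.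

**Alternative 3:** The pyranone is cut at C4–C4a.
- Forward step: the ring B arylacetic acid is esterified with the ring A phenol A10 and aminomethylenated to the enamino ester A9. Mild acid converts the enamine carbon into an iminium ion, C4a attacks it, and loss of dimethylamine gives the trisilyl ether A8.
- Merits: it is short. It needs no geometric isomer (the enamine geometry is erased in the iminium ion), no light and no current. It resembles familiar electrophilic coumarin closures.
- Weak points: A10 is a monosilylated 5-methoxyresorcinol that must be made by statistical protection, so the three ring A oxygens are again differentiated by hand. The ester oxygen of A9 has two free ortho positions. Closure next to the silyloxy group instead of next to the methoxy group would exchange the two ring A substituents, and the choice rests on silyl bulk against the electronic preference for attack para to methoxy. The aryl ester is an activated ester exposed to the dimethylamine released. Acid meets a prenyl group and aryl silyl ethers.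
- Comparison: this road is as short as the chosen one or shorter, and its chemistry is more familiar. The chosen plan sets against it a ring A that can close at one carbon only and a ring A starting material that is bought.

Key step: step 9

Assumption: 1, 3, 6 and 13 are taken as purchasable. Coumarin numbering is used for 20; in the open-chain acids ring A is numbered from the carbon bearing the side chain (C1), so its C6 becomes C8a.

## Route

Step 1
Reactants: 1 resorcinol (benzene-1,3-diol)
Product: 2 1,3-bis(methoxymethoxy)benzene
Conditions: NaH (2.4 equiv), MOMCl (2.4 equiv), DMF, 0 °C to rt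
Reagents that add atoms: chloromethyl methyl ether (MOMCl), COCCl
Why: Williamson-type O-alkylation of the bis-phenoxide; the MOM groups serve as directing groups for both metalations.

Step 2
Reactants: 2 1,3-bis(methoxymethoxy)benzene; 3 prenyl bromide (1-bromo-3-methylbut-2-ene)
Product: 5 1,3-bis(methoxymethoxy)-2-(3-methylbut-2-en-1-yl)benzene, via 2-lithio-1,3-bis(methoxymethoxy)benzene 4 (not isolated)
Conditions: n-BuLi (1.1 equiv), THF, 0 °C to rt; then CuI (10 mol %), 3, −78 °C to rt
Reagents that add atoms: none
Why: Directed ortho-metalation removes the proton between the two acetal oxygens, the most acidic ring position; copper-catalysed substitution of the primary allylic bromide by 4 gives the linear prenyl arene.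

Step 3
Reactants: 5 1,3-bis(methoxymethoxy)-2-(3-methylbut-2-en-1-yl)benzene; 6 ethylene oxide (oxirane)
Product: 8 2-[2,4-bis(methoxymethoxy)-3-(3-methylbut-2-en-1-yl)phenyl]ethan-1-ol, via aryllithium 7 (not isolated)
Conditions: n-BuLi (1.2 equiv), TMEDA (1.2 equiv), THF, 0 °C; then 6 (3 equiv, THF solution), −78 °C to rt; H2O
Reagents that add atoms: none
Why: A second directed ortho-metalation, guided by coordination of n-BuLi/TMEDA to an OMOM group, lithiates the ring carbon next to it (the two such positions of 5 are equivalent); 7 opens the epoxide by SN2 attack to give the 2-arylethanol.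

Step 4
Reactants: 8 2-[2,4-bis(methoxymethoxy)-3-(3-methylbut-2-en-1-yl)phenyl]ethan-1-ol
Product: 9 4-(2-hydroxyethyl)-2-(3-methylbut-2-en-1-yl)benzene-1,3-diol
Conditions: conc. HCl (cat.), MeOH, rt
Reagents that add atoms: none
Why: Acid-catalysed acetal exchange of the two MOM ethers with methanol; with catalytic acid at room temperature it should outpace cyclisation of the prenyl group onto a free phenol, and no carboxyl is present for the C2 phenol to lactonise onto.

Step 5
Reactants: 9 4-(2-hydroxyethyl)-2-(3-methylbut-2-en-1-yl)benzene-1,3-diol
Product: 10 4-(2-hydroxyethyl)-2-(3-methylbut-2-en-1-yl)-1,3-phenylene bis(2,2-dimethylpropanoate)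
Conditions: PivCl (2.1 equiv), K2CO3 (2.5 equiv), acetone, 0 °C to rt
Reagents that add atoms: pivaloyl chloride, CC(C)(C)C(Cl)=O
Why: Phenol-selective acylation: K2CO3 ionises only the two phenols, and the phenoxides react with the hindered acyl chloride while the neutral primary alcohol does not without a nucleophilic catalyst. Pivaloyl is also slow to migrate to the neighbouring hydroxyethyl group.

Step 6
Reactants: 10 4-(2-hydroxyethyl)-2-(3-methylbut-2-en-1-yl)-1,3-phenylene bis(2,2-dimethylpropanoate)
Product: 12 2-[2,4-bis(2,2-dimethylpropanoyloxy)-3-(3-methylbut-2-en-1-yl)phenyl]acetic acid, via arylacetaldehyde 11 (not isolated)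
Conditions: TEMPO (0.2 equiv), PhI(OAc)2 (2.2 equiv), MeCN/H2O (1:1), rt
Reagents that add atoms: water, O
Why: TEMPO-catalysed oxidation with PhI(OAc)2 in aqueous MeCN takes a primary alcohol through the aldehyde 11 and its hydrate to the acid under near-neutral conditions. These tolerate the trisubstituted alkene and the aryl pivalates, and the ester-deactivated ring does not compete for the oxidant.

Step 7
Reactants: 12 2-[2,4-bis(2,2-dimethylpropanoyloxy)-3-(3-methylbut-2-en-1-yl)phenyl]acetic acid; 13 4-hydroxy-2-methoxybenzaldehyde
Product: 17 (2E)-3-[4-(acetyloxy)-2-methoxyphenyl]-2-[2,4-bis(2,2-dimethylpropanoyloxy)-3-(3-methylbut-2-en-1-yl)phenyl]prop-2-enoic acid (carboxyl trans to ring A), via aldehyde acetate 14 (not isolated), via arylacetic mixed anhydride 15 (not isolated), via acrylic mixed anhydride 16 (not isolated)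
Conditions: Ac2O, Et3N (3 equiv), 100 °C; then H2O/THF, 60 °C; dilute HCl work-up
Reagents that add atoms: acetic anhydride, CC(=O)OC(C)=O
Why: Perkin condensation: Et3N enolises the mixed anhydride 15, which adds to aldehyde 14 (formed in the flask by acetylation of the phenol); β-elimination gives the E acid with the two aryl groups cis, as is usual for α-arylcinnamic acids, and it is isolated after hydrolysis of 16. Pivalates are used on ring B because acetate-mediated acyl exchange at the C2' ester, which would let that oxygen close a benzofuranone onto the activated carboxyl, is slow at a pivaloyl carbonyl.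

Step 8
Reactants: 17 (2E)-3-[4-(acetyloxy)-2-methoxyphenyl]-2-[2,4-bis(2,2-dimethylpropanoyloxy)-3-(3-methylbut-2-en-1-yl)phenyl]prop-2-enoic acid
Product: 18 (2Z)-3-[4-(acetyloxy)-2-methoxyphenyl]-2-[2,4-bis(2,2-dimethylpropanoyloxy)-3-(3-methylbut-2-en-1-yl)phenyl]prop-2-enoic acid (carboxyl cis to ring A)
Conditions: fac-Ir(ppy)3 (ppy = 2-phenylpyridinato, 1 mol %), blue LEDs (450 nm), degassed MeCN, rt; chromatography, recovered 17 resubmitted
Reagents that add atoms: none
Why: Triplet energy-transfer E to Z isomerisation of a cinnamic acid derivative: the planar push–pull cinnamic chromophore of 17 should accept triplet energy more readily than 18, whose ring A and carboxyl are forced out of plane, so the photostationary state should be enriched in 18. Visible-light triplet sensitisation avoids the singlet six-electron photocyclisation open to the cis-diaryl geometry of 17, and exclusion of oxygen protects the prenyl group.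

Step 9
Reactants: 18 (2Z)-3-[4-(acetyloxy)-2-methoxyphenyl]-2-[2,4-bis(2,2-dimethylpropanoyloxy)-3-(3-methylbut-2-en-1-yl)phenyl]prop-2-enoic acid
Product: 19 3-[2,4-bis(2,2-dimethylpropanoyloxy)-3-(3-methylbut-2-en-1-yl)phenyl]-5-methoxy-2-oxo-2H-chromen-7-yl acetate
Conditions: undivided cell, graphite anode, Pt cathode, n-Bu4NBF4 (0.1 M), 2,6-lutidine (1 equiv), MeCN/HFIP (9:1), constant current (about 2.2 F/mol), rt, Ar
Reagents that add atoms: none
Why: Proposed new method: anodic dehydrogenative C–O lactonisation is established for biaryl-2-carboxylic acids (closest known reaction type) and oxidative closure of Z cinnamic acids to coumarins is known under photocatalysis, but an α-aryl Z cinnamic acid has not been closed at an anode, so the step transfers the reaction type to a new substrate class. Mechanism: the lutidinium carboxylate of 18 loses one electron at graphite (at the carboxylate or at the styrene π system of ring A), the acyloxy oxygen adds to C6 of ring A (the future C8a) to give a cyclohexadienyl radical, and a second anodic electron transfer with loss of the C6 proton to 2,6-lutidine rearomatises ring A, while protons are reduced to H2 at Pt so that no chemical oxidant is present. The pyranone closes in a 6-endo-trig mode onto the arene; no stereocentre is formed, and the Z geometry from step 8 is what places the carboxyl beside ring A. Regioselectivity: of the two ortho carbons of ring A only C6 bears hydrogen, and addition at the methoxy-bearing carbon has no proton to lose and should revert. Chemoselectivity: closure onto ring B would be a 5-endo attack, and the two pivalates deactivate that ring and its benzylic–allylic CH2; ipso attack at C1 of ring A (5-exo, spiro) cannot end in a dienone because the para oxygen carries an acetyl group and no electrofugal group, so it should revert or shift to C6. The isolated trisubstituted alkene of the prenyl group is expected to need a clearly higher potential than the carboxylate, and no singlet oxygen is formed. HFIP stabilises the radical intermediates and, with the lutidinium ion, supplies protons to the cathode ahead of reduction of the acrylic acid or the coumarin, without acting as a nucleophile toward the aryl esters.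

Step 10
Reactants: 19 3-[2,4-bis(2,2-dimethylpropanoyloxy)-3-(3-methylbut-2-en-1-yl)phenyl]-5-methoxy-2-oxo-2H-chromen-7-yl acetate
Product: 20 7-hydroxy-3-[2,4-dihydroxy-3-(3-methylbut-2-en-1-yl)phenyl]-5-methoxy-2H-chromen-2-one
Conditions: NaOMe (4.5 equiv), MeOH/THF, 0 °C to rt, Ar; then 1 M HCl to pH 3
Reagents that add atoms: none
Why: Methanolysis (transesterification) of the aryl acetate and the two aryl pivalates by methoxide, under which the prenyl group is inert; any pyranone opened to the Z methyl coumarinate recloses on acidification, and degassed solvent guards the electron-rich phenoxides against air oxidation.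

## Compound list

1 | resorcinol (benzene-1,3-diol) | Oc1cccc(O)c1 | starting material
2 | 1,3-bis(methoxymethoxy)benzene | COCOc1cccc(OCOC)c1 | intermediate
3 | prenyl bromide (1-bromo-3-methylbut-2-ene) | CC(C)=CCBr | starting material
4 | [2,6-bis(methoxymethoxy)phenyl]lithium | [Li]c1c(OCOC)cccc1OCOC | intermediate
5 | 1,3-bis(methoxymethoxy)-2-(3-methylbut-2-en-1-yl)benzene | COCOc1cccc(OCOC)c1CC=C(C)C | intermediate
6 | ethylene oxide (oxirane) | C1CO1 | starting material
7 | [2,4-bis(methoxymethoxy)-3-(3-methylbut-2-en-1-yl)phenyl]lithium | [Li]c1ccc(OCOC)c(CC=C(C)C)c1OCOC | intermediate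
8 | 2-[2,4-bis(methoxymethoxy)-3-(3-methylbut-2-en-1-yl)phenyl]ethan-1-ol | COCOc1ccc(CCO)c(OCOC)c1CC=C(C)C | intermediate
9 | 4-(2-hydroxyethyl)-2-(3-methylbut-2-en-1-yl)benzene-1,3-diol | OCCc1ccc(O)c(CC=C(C)C)c1O | intermediate
10 | 4-(2-hydroxyethyl)-2-(3-methylbut-2-en-1-yl)-1,3-phenylene bis(2,2-dimethylpropanoate) | CC(C)=CCc1c(OC(=O)C(C)(C)C)ccc(CCO)c1OC(=O)C(C)(C)C | intermediate
11 | 2-[2,4-bis(2,2-dimethylpropanoyloxy)-3-(3-methylbut-2-en-1-yl)phenyl]acetaldehyde | CC(C)=CCc1c(OC(=O)C(C)(C)C)ccc(CC=O)c1OC(=O)C(C)(C)C | intermediate
12 | 2-[2,4-bis(2,2-dimethylpropanoyloxy)-3-(3-methylbut-2-en-1-yl)phenyl]acetic acid | CC(C)=CCc1c(OC(=O)C(C)(C)C)ccc(CC(=O)O)c1OC(=O)C(C)(C)C | intermediate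
13 | 4-hydroxy-2-methoxybenzaldehyde | COc1cc(O)ccc1C=O | starting material
14 | 4-formyl-3-methoxyphenyl acetate | COc1cc(OC(C)=O)ccc1C=O | intermediate
15 | acetic 2-[2,4-bis(2,2-dimethylpropanoyloxy)-3-(3-methylbut-2-en-1-yl)phenyl]acetic anhydride | CC(=O)OC(=O)Cc1ccc(OC(=O)C(C)(C)C)c(CC=C(C)C)c1OC(=O)C(C)(C)C | intermediate
16 | acetic (2E)-3-[4-(acetyloxy)-2-methoxyphenyl]-2-[2,4-bis(2,2-dimethylpropanoyloxy)-3-(3-methylbut-2-en-1-yl)phenyl]prop-2-enoic anhydride | COc1cc(OC(C)=O)ccc1/C=C(/C(=O)OC(C)=O)c1ccc(OC(=O)C(C)(C)C)c(CC=C(C)C)c1OC(=O)C(C)(C)C | intermediate
17 | (2E)-3-[4-(acetyloxy)-2-methoxyphenyl]-2-[2,4-bis(2,2-dimethylpropanoyloxy)-3-(3-methylbut-2-en-1-yl)phenyl]prop-2-enoic acid | COc1cc(OC(C)=O)ccc1/C=C(/C(=O)O)c1ccc(OC(=O)C(C)(C)C)c(CC=C(C)C)c1OC(=O)C(C)(C)C | intermediate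
18 | (2Z)-3-[4-(acetyloxy)-2-methoxyphenyl]-2-[2,4-bis(2,2-dimethylpropanoyloxy)-3-(3-methylbut-2-en-1-yl)phenyl]prop-2-enoic acid | COc1cc(OC(C)=O)ccc1/C=C(\C(=O)O)c1ccc(OC(=O)C(C)(C)C)c(CC=C(C)C)c1OC(=O)C(C)(C)C | intermediate
19 | 3-[2,4-bis(2,2-dimethylpropanoyloxy)-3-(3-methylbut-2-en-1-yl)phenyl]-5-methoxy-2-oxo-2H-chromen-7-yl acetate | COc1cc(OC(C)=O)cc2oc(=O)c(-c3ccc(OC(=O)C(C)(C)C)c(CC=C(C)C)c3OC(=O)C(C)(C)C)cc12 | intermediate
20 | 7-hydroxy-3-[2,4-dihydroxy-3-(3-methylbut-2-en-1-yl)phenyl]-5-methoxy-2H-chromen-2-one | COc1cc(O)cc2oc(=O)c(-c3ccc(O)c(CC=C(C)C)c3O)cc12 | target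

## Step count and least certain steps

Total step count: 10. Longest linear sequence: 10 steps (1 to 20); the ring A partner 13 enters unprotected in step 7.

**Step 9 (key step, proposed new method).** The most likely failure is loss of material to competing anodic pathways, not wrong regiochemistry:
- decarboxylation of the acyloxy radical before it adds to ring A;
- dearomatising ipso attack at the ring A carbon that bears the side chain;
- over-oxidation of the electron-rich coumarin product;
- electrode fouling by oligomerisation of the styrene radical cation.

The cause would be that the α-aryl group twists the carboxyl out of plane and slows the 6-endo addition relative to these processes.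

Fallback, known chemistry: it sets out from 12 and returns at 19, bypassing 17 and 18. A Perkin–Oglialoro condensation of 12 with purchased 2,4-dihydroxy-6-methoxybenzaldehyde F1 in Ac2O/Et3N at 110 °C forms the acrylic acid. The phenol ortho to the formyl group lactonises onto the activated carboxyl under the equilibrating conditions and the para phenol is acetylated, so 19 forms directly. This gives up the saving of one ring A oxygen.

**Step 8.** The isomerisation may stall at an unfavourable photostationary state, or the two geometric isomers may be hard to separate, because the twist of the α-aryl group narrows the triplet-energy difference on which selective sensitisation relies.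

Fallback: from 17, returning at 18, by ground-state equilibration. Heating 17 in Ac2O/Et3N re-forms 16, which equilibrates through reversible conjugate addition of acetate with the acetic mixed anhydride of the Z acid F2. Hydrolysis gives the thermodynamic mixture of 17 and 18, which is separated by chromatography with 17 returned to the equilibration.

**Step 7.** Acyl transfer from the C2' ester to the activated carboxyl, with closure of the five-membered lactone, or incomplete condensation of two ortho-substituted partners at the temperature needed.

Fallback: from 12, returning at 17, by low-temperature aldol addition and elimination on an ester that is cleaved under neutral conditions.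
- 12 is alkylated with allyl bromide/KHCO3 in DMF to the allyl ester F3.
- Its lithium enolate (LiN(SiMe3)2, THF, −78 °C) adds to 14, prepared separately from 13 with Ac2O/pyridine, to give the β-hydroxy ester F4.
- Mesylation (MsCl, Et3N) and elimination with DBU give the allyl E acrylate F5.
- Pd(PPh3)4 with PhSiH3 removes the allyl group to give 17.

**Step 3.** Deprotonation at the benzylic–allylic CH2 of the prenyl group may compete with ring metalation, because that position is the more acidic one and is also flanked by two coordinating acetal oxygens.

Fallback: from 5, returning at 8 through 7. Bromination of 5 with NBS in MeCN at 0 °C at the activated ring position gives 1-bromo-2,4-bis(methoxymethoxy)-3-(3-methylbut-2-en-1-yl)benzene F6. Bromine–lithium exchange with n-BuLi at −78 °C generates 7 at a temperature where proton abstraction does not compete, and 7 is trapped with 6 as before.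

**Step 5.** Incomplete acylation of the phenol flanked by the prenyl and hydroxyethyl groups, or acylation of (or acyl migration to) the primary alcohol, since the product is a hindered aryl ester next to a free hydroxyl.

Fallback: from 9, returning at 10, by temporary protection of the alcohol.
- Tritylation (TrCl, pyridine) gives 4-[2-(triphenylmethoxy)ethyl]-2-(3-methylbut-2-en-1-yl)benzene-1,3-diol F7.
- Exhaustive pivaloylation (PivCl, Et3N, DMAP) gives the bis-pivalate F8.
- Detritylation with catalytic TsOH in MeOH/CH2Cl2 at rt gives 10. The phenols are esterified at that stage and cannot cyclise onto the prenyl group.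

## Further compounds

F1 | step 9 | 2,4-dihydroxy-6-methoxybenzaldehyde | COc1cc(O)cc(O)c1C=O
F2 | step 8 | acetic (2Z)-3-[4-(acetyloxy)-2-methoxyphenyl]-2-[2,4-bis(2,2-dimethylpropanoyloxy)-3-(3-methylbut-2-en-1-yl)phenyl]prop-2-enoic anhydride | COc1cc(OC(C)=O)ccc1/C=C(\C(=O)OC(C)=O)c1ccc(OC(=O)C(C)(C)C)c(CC=C(C)C)c1OC(=O)C(C)(C)C
F3 | step 7 | prop-2-en-1-yl 2-[2,4-bis(2,2-dimethylpropanoyloxy)-3-(3-methylbut-2-en-1-yl)phenyl]acetate | C=CCOC(=O)Cc1ccc(OC(=O)C(C)(C)C)c(CC=C(C)C)c1OC(=O)C(C)(C)C
F4 | step 7 | prop-2-en-1-yl 3-[4-(acetyloxy)-2-methoxyphenyl]-2-[2,4-bis(2,2-dimethylpropanoyloxy)-3-(3-methylbut-2-en-1-yl)phenyl]-3-hydroxypropanoate (mixture of diastereomers) | C=CCOC(=O)C(c1ccc(OC(=O)C(C)(C)C)c(CC=C(C)C)c1OC(=O)C(C)(C)C)C(O)c1ccc(OC(C)=O)cc1OC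
F5 | step 7 | prop-2-en-1-yl (2E)-3-[4-(acetyloxy)-2-methoxyphenyl]-2-[2,4-bis(2,2-dimethylpropanoyloxy)-3-(3-methylbut-2-en-1-yl)phenyl]prop-2-enoate | C=CCOC(=O)/C(=C/c1ccc(OC(C)=O)cc1OC)c1ccc(OC(=O)C(C)(C)C)c(CC=C(C)C)c1OC(=O)C(C)(C)C
F6 | step 3 | 1-bromo-2,4-bis(methoxymethoxy)-3-(3-methylbut-2-en-1-yl)benzene | COCOc1ccc(Br)c(OCOC)c1CC=C(C)C
F7 | step 5 | 4-[2-(triphenylmethoxy)ethyl]-2-(3-methylbut-2-en-1-yl)benzene-1,3-diol | CC(C)=CCc1c(O)ccc(CCOC(c2ccccc2)(c2ccccc2)c2ccccc2)c1O
F8 | step 5 | 4-[2-(triphenylmethoxy)ethyl]-2-(3-methylbut-2-en-1-yl)-1,3-phenylene bis(2,2-dimethylpropanoate) | CC(C)=CCc1c(OC(=O)C(C)(C)C)ccc(CCOC(c2ccccc2)(c2ccccc2)c2ccccc2)c1OC(=O)C(C)(C)C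
A1 | alternative 1 | 3-[2,4-bis(methoxymethoxy)-3-(3-methylbut-2-en-1-yl)phenyl]-5-methoxy-7-(methoxymethoxy)-2H-chromen-2-one | COc1cc(OCOC)cc2oc(=O)c(-c3ccc(OCOC)c(CC=C(C)C)c3OCOC)cc12
A2 | alternative 1 | 3-methoxy-5-(methoxymethoxy)-2-(trimethylsilyl)phenyl trifluoromethanesulfonate | COc1cc(OCOC)cc(OS(=O)(=O)C(F)(F)F)c1[Si](C)(C)C
A3 | alternative 1 | ({2-[2,4-bis(methoxymethoxy)-3-(3-methylbut-2-en-1-yl)phenyl]-1-methoxyethenyl}oxy)trimethylsilane | COC(O[Si](C)(C)C)=Cc1ccc(OCOC)c(CC=C(C)C)c1OCOC
A4 | alternative 1 | N,N-dimethylformamide | CN(C)C=O
A5 | alternative 2 | 3-[2-hydroxy-3-(3-methylbut-2-en-1-yl)-4-(triisopropylsilyloxy)phenyl]-5-methoxy-7-(triisopropylsilyloxy)-2H-chromen-2-one | COc1cc(O[Si](C(C)C)(C(C)C)C(C)C)cc2oc(=O)c(-c3ccc(O[Si](C(C)C)(C(C)C)C(C)C)c(CC=C(C)C)c3O)cc12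
A6 | alternative 2 | 3-[(1E)-4-diazo-3-oxobut-1-en-1-yl]-5-methoxy-7-(triisopropylsilyloxy)-2H-chromen-2-one | COc1cc(O[Si](C(C)C)(C(C)C)C(C)C)cc2oc(=O)c(/C=C/C(=O)C=[N+]=[N-])cc12
A7 | alternative 2 | triisopropyl[(5-methylhex-4-en-1-yn-1-yl)oxy]silane | CC(C)=CCC#CO[Si](C(C)C)(C(C)C)C(C)C
A8 | alternative 3 | 3-[2,4-bis(tert-butyldimethylsilyloxy)-3-(3-methylbut-2-en-1-yl)phenyl]-5-methoxy-7-(triisopropylsilyloxy)-2H-chromen-2-one | COc1cc(O[Si](C(C)C)(C(C)C)C(C)C)cc2oc(=O)c(-c3ccc(O[Si](C)(C)C(C)(C)C)c(CC=C(C)C)c3O[Si](C)(C)C(C)(C)C)cc12
A9 | alternative 3 | 3-methoxy-5-(triisopropylsilyloxy)phenyl 2-[2,4-bis(tert-butyldimethylsilyloxy)-3-(3-methylbut-2-en-1-yl)phenyl]-3-(dimethylamino)prop-2-enoate | CN(C)C=C(C(=O)Oc1cc(OC)cc(O[Si](C(C)C)(C(C)C)C(C)C)c1)c1ccc(O[Si](C)(C)C(C)(C)C)c(CC=C(C)C)c1O[Si](C)(C)C(C)(C)C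
A10 | alternative 3 | 3-methoxy-5-(triisopropylsilyloxy)phenol | COc1cc(O)cc(O[Si](C(C)C)(C(C)C)C(C)C)c1
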